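**Plan**
- Retrosynthetic cuts: (i) the ketone C1(=O)–aryl bond to C1 of the 4-hydroxy-3,5-dimethoxyphenyl (syringyl) ring; (ii) the C2–O ether bond to the guaiacyl ring oxygen; (iii) three O–Si bonds of temporary silyl ethers (C3–OH, the propanol OH, the syringyl 4-OH).
- Forward order: a D-glycerate C3 unit is O-arylated at C2 with silyl-protected dihydroconiferyl alcohol (Mitsunobu), the ester is turned into an S-phenyl thioester, the thioester is joined to a syringyl boronic acid, and all three silyl groups are removed last. The chain stays acyclic; no ring is built.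
- Stereochemistry: the only stereocentre, C2 (S), comes from methyl (R)-glycerate (chiral pool) by SN2 inversion in the Mitsunobu step and is carried unchanged from there.
- Enabling feature: the ketone carbon C1 lies between the syringyl ring and C2, whose H is α to the C=O, geminal to an aryloxy group and β to the C3 oxygen. The aryl ketone is therefore the most epimerisable and elimination-prone compound of the route and must be made late and without base. A thioester C(acyl)–S bond is the one bond Pd(0) enters, and the syringyl ring is symmetric about its C1–C4 axis, so its 1-boronic acid is a single regioisomer.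

Key step: step 8

Remark: compounds 1, 3 and 8 are taken as commercially available; the stereocentre of the target is (S) by CIP analysis of the given SMILES.

**Step 1**
Reactants: 1 dihydroconiferyl alcohol [4-(3-hydroxypropyl)-2-methoxyphenol]
Product: 2 4-[3-(tert-butyldimethylsilyloxy)propyl]-2-methoxyphenol
Conditions: TBSCl (1.05 equiv), imidazole, CH2Cl2, 0 °C
Reagents that add atoms: tert-butyldimethylsilyl chloride (TBSCl), CC(C)(C)[Si](C)(C)Cl
Why: Chemoselective O-silylation under neutral imidazole conditions with limiting TBSCl, in which the unhindered primary aliphatic OH should react ahead of the ortho-methoxy-flanked, hydrogen-bonded phenol, so that only the phenol remains free for the later Mitsunobu etherification.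

**Step 2**
Reactants: 3 methyl (R)-2,2-dimethyl-1,3-dioxolane-4-carboxylate
Product: 4 methyl (R)-2,3-dihydroxypropanoate
Conditions: Amberlyst-15 (H+), MeOH/H2O 10:1, rt; filter, concentrate
Reagents that add atoms: none
Why: Acid-catalysed acetonide hydrolysis, which breaks only the ketal C–O bonds, leaves the C2 stereocentre untouched, and in methanol makes any transesterification degenerate.

**Step 3**
Reactants: 4 methyl (R)-2,3-dihydroxypropanoate
Product: 5 methyl (R)-3-(tert-butyldimethylsilyloxy)-2-hydroxypropanoate
Conditions: TBSCl (1.05 equiv), imidazole, CH2Cl2, 0 °C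
Reagents that add atoms: tert-butyldimethylsilyl chloride (TBSCl), CC(C)(C)[Si](C)(C)Cl
Why: Regioselective silylation of the primary OH over the more hindered and less nucleophilic secondary OH α to the ester, a standard differentiation of glycerate esters.

**Step 4**
Reactants: 2 4-[3-(tert-butyldimethylsilyloxy)propyl]-2-methoxyphenol; 5 methyl (R)-3-(tert-butyldimethylsilyloxy)-2-hydroxypropanoate
Product: 6 methyl (S)-3-(tert-butyldimethylsilyloxy)-2-{4-[3-(tert-butyldimethylsilyloxy)propyl]-2-methoxyphenoxy}propanoate
Conditions: PPh3, DIAD, THF, 0 °C → rt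
Reagents that add atoms: none
Why: Mitsunobu etherification, in which the phenol (pKa about 10) displaces the alkoxyphosphonium of the α-hydroxy ester by SN2 with clean inversion, so that the (R) chiral-pool centre becomes the (S) aryl ether centre of the target.

**Step 5**
Reactants: 6 methyl (S)-3-(tert-butyldimethylsilyloxy)-2-{4-[3-(tert-butyldimethylsilyloxy)propyl]-2-methoxyphenoxy}propanoate
Product: 7 S-phenyl (S)-3-(tert-butyldimethylsilyloxy)-2-{4-[3-(tert-butyldimethylsilyloxy)propyl]-2-methoxyphenoxy}propanethioate
Conditions: Me3Al, PhSH, CH2Cl2, 0 °C (forms Me2AlSPh); then 6, 0 °C → rt; aq. Rochelle salt work-up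
Reagents that add atoms: thiophenol, Sc1ccccc1
Why: Ester-to-thioester exchange with a dimethylaluminium thiolate (aluminium-thiolate transacylation), a Lewis-acidic and non-basic reagent that should exchange OMe for SPh at the carbonyl without removing the C2–H or disturbing the silyl ethers.

**Step 6**
Reactants: 8 4-bromo-2,6-dimethoxyphenol
Product: 9 (4-bromo-2,6-dimethoxyphenoxy)(tert-butyl)dimethylsilane
Conditions: TBSCl, imidazole, DMF, rt
Reagents that add atoms: tert-butyldimethylsilyl chloride (TBSCl), CC(C)(C)[Si](C)(C)Cl
Why: Standard phenol silylation in DMF, which should overcome the two flanking methoxy groups and masks the acidic OH for the lithiation and for the copper-mediated coupling.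

**Step 7**
Reactants: 9 (4-bromo-2,6-dimethoxyphenoxy)(tert-butyl)dimethylsilane
Product: 12 [4-(tert-butyldimethylsilyloxy)-3,5-dimethoxyphenyl]boronic acid, via aryllithium 10 (not isolated), via lithium aryl(triisopropoxy)borate 11 (not isolated)
Conditions: n-BuLi, THF, −78 °C; B(OiPr)3, −78 °C → rt; 1 M aq. HCl, 0 °C, short contact
Reagents that add atoms: triisopropyl borate, CC(C)OB(OC(C)C)OC(C)C; water, O
Why: Bromine–lithium exchange at −78 °C is faster than any ortho-metalation, the para silyloxy group cannot migrate to the carbanion, and trapping with a trialkyl borate followed by mild hydrolysis is the standard boronic acid synthesis.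

**Step 8**
Reactants: 7 S-phenyl (S)-3-(tert-butyldimethylsilyloxy)-2-{4-[3-(tert-butyldimethylsilyloxy)propyl]-2-methoxyphenoxy}propanethioate; 12 [4-(tert-butyldimethylsilyloxy)-3,5-dimethoxyphenyl]boronic acid (1.5 equiv)
Product: 13 (S)-3-(tert-butyldimethylsilyloxy)-1-[4-(tert-butyldimethylsilyloxy)-3,5-dimethoxyphenyl]-2-{4-[3-(tert-butyldimethylsilyloxy)propyl]-2-methoxyphenoxy}propan-1-one
Conditions: Pd2(dba)3 (2.5 mol %), P(OEt)3 (20 mol %), copper(I) thiophene-2-carboxylate (CuTC, 1.5 equiv), THF, rt, Ar
Reagents that add atoms: none
Why: Pd(0) inserts into the C(acyl)–S bond of 7; CuTC then binds the sulfur on palladium while its carboxylate activates the boron of 12, so the aryl group passes from boron to palladium at neutral pH and reductive elimination forms the C(=O)–C1(aryl) bond. The closest known reaction type is the Liebeskind–Srogl thioester–boronic acid ketone synthesis, which is established for α-amino acid thiol esters giving α-amino ketones without loss of configuration. No ring is closed and no new stereocentre is formed; C2 (S), set in step 4, is only carried through. The step needs retention at C2–H (α to the new ketone and geminal to the aryloxy group) and no β-elimination of the C3 silyloxy group; both are secured because no base stronger than a carboxylate is present and the reaction runs at room temperature. Chemoselectivity is secured because the acyl C–S bond is the only bond in either partner that Pd(0) can enter (no carbon–halogen bond), the boronic acid ring is symmetric so only one regioisomer can form, and the 4-OH is silylated so that no copper phenoxide forms.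

**Step 9**
Reactants: 13 (S)-3-(tert-butyldimethylsilyloxy)-1-[4-(tert-butyldimethylsilyloxy)-3,5-dimethoxyphenyl]-2-{4-[3-(tert-butyldimethylsilyloxy)propyl]-2-methoxyphenoxy}propan-1-one
Product: 14 (S)-3-hydroxy-1-(4-hydroxy-3,5-dimethoxyphenyl)-2-[4-(3-hydroxypropyl)-2-methoxyphenoxy]propan-1-one
Conditions: HF·pyridine (excess), THF, 0 °C → rt; pH 7 phosphate buffer work-up
Reagents that add atoms: none
Why: Fluoride-driven global desilylation, which should cleave the two primary alkyl and the one aryl Si–O bond under weakly acidic conditions, where the C2–H is not removed and neither retro-aldol cleavage nor β-elimination of the new β-hydroxy ketone is expected.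

**Compound list**
1 | dihydroconiferyl alcohol, 4-(3-hydroxypropyl)-2-methoxyphenol | COc1cc(CCCO)ccc1O | starting material
2 | 4-[3-(tert-butyldimethylsilyloxy)propyl]-2-methoxyphenol | COc1cc(CCCO[Si](C)(C)C(C)(C)C)ccc1O | intermediate
3 | methyl (R)-2,2-dimethyl-1,3-dioxolane-4-carboxylate | COC(=O)[C@H]1COC(C)(C)O1 | starting material
4 | methyl (R)-2,3-dihydroxypropanoate | COC(=O)[C@H](O)CO | intermediate
5 | methyl (R)-3-(tert-butyldimethylsilyloxy)-2-hydroxypropanoate | COC(=O)[C@H](O)CO[Si](C)(C)C(C)(C)C | intermediate
6 | methyl (S)-3-(tert-butyldimethylsilyloxy)-2-{4-[3-(tert-butyldimethylsilyloxy)propyl]-2-methoxyphenoxy}propanoate | COc1cc(CCCO[Si](C)(C)C(C)(C)C)ccc1O[C@@H](CO[Si](C)(C)C(C)(C)C)C(=O)OC | intermediate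
7 | S-phenyl (S)-3-(tert-butyldimethylsilyloxy)-2-{4-[3-(tert-butyldimethylsilyloxy)propyl]-2-methoxyphenoxy}propanethioate | COc1cc(CCCO[Si](C)(C)C(C)(C)C)ccc1O[C@@H](CO[Si](C)(C)C(C)(C)C)C(=O)Sc1ccccc1 | intermediate
8 | 4-bromo-2,6-dimethoxyphenol | COc1cc(Br)cc(OC)c1O | starting material
9 | (4-bromo-2,6-dimethoxyphenoxy)(tert-butyl)dimethylsilane | COc1cc(Br)cc(OC)c1O[Si](C)(C)C(C)(C)C | intermediate
10 | [4-(tert-butyldimethylsilyloxy)-3,5-dimethoxyphenyl]lithium (not isolated) | [Li]c1cc(OC)c(O[Si](C)(C)C(C)(C)C)c(OC)c1 | intermediate
11 | lithium [4-(tert-butyldimethylsilyloxy)-3,5-dimethoxyphenyl]triisopropoxyborate (not isolated) | [Li+].CC(C)O[B-](OC(C)C)(OC(C)C)c1cc(OC)c(O[Si](C)(C)C(C)(C)C)c(OC)c1 | intermediate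
12 | [4-(tert-butyldimethylsilyloxy)-3,5-dimethoxyphenyl]boronic acid | COc1cc(B(O)O)cc(OC)c1O[Si](C)(C)C(C)(C)C | intermediate
13 | (S)-3-(tert-butyldimethylsilyloxy)-1-[4-(tert-butyldimethylsilyloxy)-3,5-dimethoxyphenyl]-2-{4-[3-(tert-butyldimethylsilyloxy)propyl]-2-methoxyphenoxy}propan-1-one | COc1cc(CCCO[Si](C)(C)C(C)(C)C)ccc1O[C@@H](CO[Si](C)(C)C(C)(C)C)C(=O)c1cc(OC)c(O[Si](C)(C)C(C)(C)C)c(OC)c1 | intermediate
14 | (S)-3-hydroxy-1-(4-hydroxy-3,5-dimethoxyphenyl)-2-[4-(3-hydroxypropyl)-2-methoxyphenoxy]propan-1-one | COc1cc(CCCO)ccc1O[C@@H](CO)C(=O)c1cc(OC)c(O)c(OC)c1 | target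

**Step count**
Total steps: 9. Longest linear sequence: 6 steps (3 → 4 → 5 → 6 → 7 → 13 → 14, steps 2, 3, 4, 5, 8, 9).

**Steps most likely to fail**

Step 8. The electron-rich boronic acid may undergo protodeboronation or homocoupling faster than it transmetalates, the acyl-palladium intermediate may lose CO, or the C2 centre may erode during a slow coupling. The fallback replaces the catalytic coupling by acyl substitution on a Weinreb amide. It sets out from ester 6, which with MeNH(OMe)·HCl and Me3Al in CH2Cl2 (0 °C → rt) should give (S)-3-(tert-butyldimethylsilyloxy)-2-{4-[3-(tert-butyldimethylsilyloxy)propyl]-2-methoxyphenoxy}-N-methoxy-N-methylpropanamide F1. Aryllithium 10, made from bromide 9 with n-BuLi in THF at −78 °C, is then added at −78 °C to give the chelated lithium N-methoxy-N-methyl hemiaminal alkoxide F2. This adduct keeps the carbonyl masked, so no ketone is exposed to the organolithium. A cold quench with AcOH in THF at −78 °C should release the ketone, and the fallback comes back to the route at 13.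

Step 4. Substitution at the α-carbon may be slow because of the neighbouring silyloxymethyl group and the ortho-methoxy phenol, so that alkylation of the hydrazide by-product or elimination competes. The fallback replaces the redox condensation by a sulfonate displacement. It sets out from 5, which with Tf2O and 2,6-lutidine in CH2Cl2 at −78 °C should give methyl (R)-3-(tert-butyldimethylsilyloxy)-2-(trifluoromethylsulfonyloxy)propanoate F3. Phenol 2 with K2CO3 in MeCN at 0 °C should then displace the triflate by SN2 with inversion, and the fallback comes back to the route at 6.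

Step 5. The aluminium thiolate exchange may stop short of completion, the Lewis acid may strip a silyl ether, or the thioester may partly epimerise through an aluminium enolate. The fallback replaces direct exchange by hydrolysis and condensation. It sets out from 6, which with LiOH in THF/H2O at 0 °C should give (S)-3-(tert-butyldimethylsilyloxy)-2-{4-[3-(tert-butyldimethylsilyloxy)propyl]-2-methoxyphenoxy}propanoic acid F4. Coupling with PhSH, EDC·HCl and HOBt in CH2Cl2 at 0 °C should then give the thioester, and the fallback comes back to the route at 7.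

**Further compounds**
F1 | step 8 | (S)-3-(tert-butyldimethylsilyloxy)-2-{4-[3-(tert-butyldimethylsilyloxy)propyl]-2-methoxyphenoxy}-N-methoxy-N-methylpropanamide | COc1cc(CCCO[Si](C)(C)C(C)(C)C)ccc1O[C@@H](CO[Si](C)(C)C(C)(C)C)C(=O)N(C)OC
F2 | step 8 | lithium (2S)-3-(tert-butyldimethylsilyloxy)-1-[4-(tert-butyldimethylsilyloxy)-3,5-dimethoxyphenyl]-2-{4-[3-(tert-butyldimethylsilyloxy)propyl]-2-methoxyphenoxy}-1-[methoxy(methyl)amino]propan-1-olate (not isolated) | COc1cc(CCCO[Si](C)(C)C(C)(C)C)ccc1O[C@@H](CO[Si](C)(C)C(C)(C)C)C(O[Li])(N(C)OC)c1cc(OC)c(O[Si](C)(C)C(C)(C)C)c(OC)c1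
F3 | step 4 | methyl (R)-3-(tert-butyldimethylsilyloxy)-2-(trifluoromethylsulfonyloxy)propanoate | COC(=O)[C@H](OS(=O)(=O)C(F)(F)F)CO[Si](C)(C)C(C)(C)C
F4 | step 5 | (S)-3-(tert-butyldimethylsilyloxy)-2-{4-[3-(tert-butyldimethylsilyloxy)propyl]-2-methoxyphenoxy}propanoic acid | COc1cc(CCCO[Si](C)(C)C(C)(C)C)ccc1O[C@@H](CO[Si](C)(C)C(C)(C)C)C(=O)O
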